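**Target:**
(1R,2R,3S)-1-(3,4-dimethoxyphenyl)-6,7-dimethoxy-2,3-dimethyl-1,2,3,4-tetrahydronaphthalene. This is the all-trans aryltetralin lignan galbulin (C1-aryl trans to C2-methyl, C2-methyl trans to C3-methyl), C22H28O4, which is exactly twice C11H14O2.

**Retrosynthetic overview**
1. The target is a redox-neutral head-to-head cyclodimer of two propenylarene units, so the C2–C3 bond (lignan 8–8′) and the C1–C8a bond (lignan 7′–6) are cut in one operation.
2. Feedstock: methyl eugenol 1, isomerised to (E)-methyl isoeugenol 2.
3. Key operation: radical-cation dimerisation of 2 under a chiral counter-anion sets the 8–8′ bond and both methyl-bearing centres, giving the all-trans cyclobutane 3 (not isolated).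
4. In the same pot, 3 is reopened to the 1,4-radical cation, whose benzylic cation closes onto the veratryl ring para to OMe; H-atom return gives the target 4.
5. Ring order: only ring B (the saturated ring of the tetralin) is built; ring A and the pendant aryl ring come unchanged from 2.

**Assumptions**
- The facial bias of the chiral anion cannot be predicted with certainty. The antipode of the anion (from (R)- or (S)-BINOL) that gives 3 and 4 and not their mirror images is fixed by one test run; it is written IDPi* below.
- IDPi* is a confined imidodiphosphorimidate anion [(ArO)2P(=NTf)–N–P(=NTf)(OAr)2]−, each (ArO)2 being a 3,3′-diaryl-1,1′-bi-2-naphtholate. Its 2,4,6-tris(4-methoxyphenyl)pyrylium salt is made by anion exchange from the commercial pyrylium tetrafluoroborate.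

**Route**

Step 1
Reactants: 1 methyl eugenol (4-allyl-1,2-dimethoxybenzene)
Product: 2 (E)-methyl isoeugenol (1,2-dimethoxy-4-[(E)-prop-1-en-1-yl]benzene)
Conditions: [CpRu(NCMe)(L)]PF6 (1 mol %; L = 2-(di-isopropylphosphino)-4-tert-butyl-1-methylimidazole), acetone, 40 °C; distil
Reagents that add atoms: none
Why: Metal-mediated 1,3-hydrogen shift (alkene isomerisation through a ruthenium allyl, with the imidazole nitrogen as internal base) moves the double bond by one position into conjugation with the arene and gives the E isomer almost exclusively; no stereocentre is formed and no atom is gained or lost.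

Step 2
Reactants: 2 (E)-methyl isoeugenol (two molecules, joined head-to-head)
Product: 4 (1R,2R,3S)-1-(3,4-dimethoxyphenyl)-6,7-dimethoxy-2,3-dimethyl-1,2,3,4-tetrahydronaphthalene, via all-trans cyclobutane dimer 3 (not isolated)
Conditions: a) 2,4,6-tris(4-methoxyphenyl)pyrylium IDPi* salt (2 mol %), degassed CH2Cl2/pentane 1:1, −78 °C, 455 nm LEDs, until 2 is consumed; b) add (PhS)2 (10 mol %), −78 → 0 °C, 455 nm LEDs; chromatography, recrystallise
Reagents that add atoms: none
Why: Proposed new method: asymmetric counter-anion-directed photoredox catalysis, in which the excited pyrylium oxidises 2 to its radical cation, held as a contact ion pair by the confined chiral anion while its C8 adds to C8 of a second molecule of 2 (this fixes both methyl-bearing centres, trans to each other and in one absolute sense) and the adduct closes to the all-trans [2+2] dimer 3; once the alkene is gone and the thiyl/thiol H-atom shuttle is added, re-oxidation of 3 reopens the strained bis-benzylic bond to the same 1,4-radical cation, whose benzylic cation closes onto the veratryl ring para to a methoxy group through a chair-like transition state with the aryl group pseudo-equatorial (C1 trans to the C2-methyl), and deprotonation followed by H-atom transfer from PhSH to the benzylic radical gives 4 with the two methyl centres untouched; the closest known reaction types are the radical-cation [2+2] dimerisation of anethole-type propenylarenes to all-trans cyclobutane lignans, chiral-anion-controlled radical-cation cyclopropanation of the same alkenes, and the acridinium/disulfide formal [4+2] dimerisation of styrenes to 1-aryltetralins.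

**Compound list**
1 | methyl eugenol (4-allyl-1,2-dimethoxybenzene) | COc1ccc(CC=C)cc1OC | starting material
2 | (E)-methyl isoeugenol (1,2-dimethoxy-4-[(E)-prop-1-en-1-yl]benzene) | COc1ccc(/C=C/C)cc1OC | intermediate
3 | (1S,2S,3R,4R)-1,2-bis(3,4-dimethoxyphenyl)-3,4-dimethylcyclobutane (all-trans, C2-symmetric) | COc1ccc(cc1OC)[C@H]1[C@H](C)[C@@H](C)[C@@H]1c1ccc(OC)c(OC)c1 | intermediate
4 | (1R,2R,3S)-1-(3,4-dimethoxyphenyl)-6,7-dimethoxy-2,3-dimethyl-1,2,3,4-tetrahydronaphthalene | COc1ccc([C@@H]2c3cc(OC)c(OC)cc3C[C@H](C)[C@H]2C)cc1OC | target

**Totals**
Total step count: 2. Longest linear sequence: 2.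

**Steps most likely to fail**
The route has only two steps, so step 2 is entered once for each of its two stages.

1. Step 2, stage a (absolute stereocontrol by the ion pair). The chiral anion may give low ee in the 8–8′ bond formation. The fallback sets out from 2 and comes back at 4, and replaces asymmetric catalysis by resolution. 2 is dimerised with achiral 9-mesityl-10-methylacridinium tetrafluoroborate (2.5 mol %) and (PhS)2 (10 mol %) in 1,2-dichloroethane under 450 nm light at room temperature, all components present from the start. The racemic cyclobutane may build up, that is 3 together with (1R,2R,3S,4S)-1,2-bis(3,4-dimethoxyphenyl)-3,4-dimethylcyclobutane F1, and is consumed in the same pot. The racemic all-trans tetralin results, that is 4 together with (1S,2S,3R)-1-(3,4-dimethoxyphenyl)-6,7-dimethoxy-2,3-dimethyl-1,2,3,4-tetrahydronaphthalene F2. Preparative chiral SFC on a polysaccharide carbamate phase separates 4 from F2.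

2. Step 2, stage b (ring expansion of 3). The reopened radical cation may fall apart to monomer 2, which then consumes the thiol by thiol-ene addition, or the transient strong acid may divert 2 to indane-type dimers. The fallback sets out from 3 (isolated and recrystallised by stopping step 2 after stage a) and comes back at 4, and replaces the radical-cation ring expansion by a two-electron route. Reductive cleavage of the strained bis-benzylic C1–C2 bond with Li in liquid NH3/THF at −78 °C, quenched with NH4Cl, gives (2S,3S)-1,4-bis(3,4-dimethoxyphenyl)-2,3-dimethylbutane F3 with both methyl-bearing centres untouched. DDQ (1.05 equiv) in CH2Cl2/TFA at 0 °C then removes a benzylic hydride, and the cation closes onto the other veratryl ring para to methoxy (oxidative Friedel–Crafts cyclisation) to give 4, with the aryl group trans to the neighbouring methyl.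

3. Step 1 (E purity of 2). Residual Z isomer or allyl isomer would erode selectivity in step 2. The fallback sets out from 1 and comes back at 2, and uses addition–elimination in place of metal-catalysed isomerisation. HBr (33 % in AcOH, 0 °C) adds in the Markovnikov sense to give racemic 4-(2-bromopropyl)-1,2-dimethoxybenzene F4. KOtBu in DMSO at room temperature eliminates HBr toward the conjugated alkene and equilibrates it to the E isomer 2, which is distilled.

**Further compounds**
F1 | step 2 | (1R,2R,3S,4S)-1,2-bis(3,4-dimethoxyphenyl)-3,4-dimethylcyclobutane (mirror image of 3) | COc1ccc(cc1OC)[C@@H]1[C@@H](C)[C@H](C)[C@H]1c1ccc(OC)c(OC)c1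
F2 | step 2 | (1S,2S,3R)-1-(3,4-dimethoxyphenyl)-6,7-dimethoxy-2,3-dimethyl-1,2,3,4-tetrahydronaphthalene (mirror image of 4) | COc1ccc([C@H]2c3cc(OC)c(OC)cc3C[C@@H](C)[C@@H]2C)cc1OC
F3 | step 2 | (2S,3S)-1,4-bis(3,4-dimethoxyphenyl)-2,3-dimethylbutane | COc1ccc(C[C@H](C)[C@@H](C)Cc2ccc(OC)c(OC)c2)cc1OC
F4 | step 1 | 4-(2-bromopropyl)-1,2-dimethoxybenzene (racemic) | COc1ccc(CC(C)Br)cc1OC
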